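**Plan**
1. Numbering: each ring A has C1 (CH2CH2 arm), C2 (central CH2), C3 (OMe), C4 (H), C5 (OH) and C6 (H). Rings B are the two guaiacyl rings.
2. Enabling feature: the central CH2, C2/C2' and the oxygen-bearing C3/C3' form the skeleton of a propane-1,1,3,3-tetracarboxylate, and C1-C6-C5-C4 of each ring A is a 6-arylhex-3-en-2-one. The retrosynthesis therefore cuts C2-C1 and C4-C3 in both rings A (four bonds).
3. Forward: rings B come ready-made in dihydroconiferyl alcohol, which is benzylated, oxidised and olefinated to the enone. The tetraallyl tetraester is made from diallyl malonate and formaldehyde.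
4. Both rings A arise in one operation by a two-directional Michael-Claisen annulation. The allyl ester left on each quaternary C2 is kept as the handle for aromatisation.
5. The open C5 carbonyls are masked as benzyl enol ethers. Pd-catalysed decarboxylation-dehydrogenation then aromatises both rings and frees only the C3 hydroxyls, which are methylated, and one hydrogenolysis removes all four benzyl groups.
6. Stereochemistry: the target has no stereocentre. The four transient centres made in the annulation become sp2 on aromatisation.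

Key step: step 5

Remark: the target SMILES contains no stereocentre and no double-bond geometry, so the compound is achiral and no enantioselective step is needed. Compounds 10-12 are carried as diastereomer mixtures, and 11 is drawn in its diketo form.

Step 1
Reactants: 1 3-(4-hydroxy-3-methoxyphenyl)propan-1-ol (dihydroconiferyl alcohol)
Product: 2 3-(4-benzyloxy-3-methoxyphenyl)propan-1-ol
Conditions: BnBr, K2CO3, acetone, reflux
Reagents that add atoms: benzyl bromide, BrCc1ccccc1
Why: Williamson ether synthesis, in which K2CO3 deprotonates only the phenol and not the primary alcohol, so benzylation is chemoselective for the phenolic oxygen.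

Step 2
Reactants: 2 3-(4-benzyloxy-3-methoxyphenyl)propan-1-ol
Product: 3 3-(4-benzyloxy-3-methoxyphenyl)propanal
Conditions: TEMPO (cat.), PhI(OAc)2, CH2Cl2, rt
Reagents that add atoms: none
Why: TEMPO/PhI(OAc)2 (oxoammonium) oxidation of a primary alcohol stops at the aldehyde and tolerates the benzyl ether and the electron-rich arene.

Step 3
Reactants: 3 3-(4-benzyloxy-3-methoxyphenyl)propanal; 4 1-(triphenylphosphoranylidene)propan-2-one
Product: 5 (E)-6-(4-benzyloxy-3-methoxyphenyl)hex-3-en-2-one
Conditions: CH2Cl2, rt to 40 °C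
Reagents that add atoms: none
Why: Wittig olefination with a stabilised acyl ylide is reliably E-selective with unbranched aliphatic aldehydes, and the alkene geometry is consumed again in step 5.

Step 4
Reactants: 6 diallyl malonate (2 equiv); 7 formaldehyde (37% aqueous solution)
Product: 9 tetraallyl propane-1,1,3,3-tetracarboxylate, via diallyl 2-methylidenemalonate 8 (not isolated)
Conditions: Et2NH (cat.), neat, 5 °C to rt, then 90 °C
Reagents that add atoms: none
Why: This is the classical Knoevenagel condensation-Michael addition of two malonates with formaldehyde, in which the amine-catalysed condensation gives 8 and the second malonate traps it at once.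

Step 5
Reactants: 9 tetraallyl propane-1,1,3,3-tetracarboxylate; 5 (E)-6-(4-benzyloxy-3-methoxyphenyl)hex-3-en-2-one (2.3 equiv)
Product: 11 diallyl 1,1'-methylenebis{6-[2-(4-benzyloxy-3-methoxyphenyl)ethyl]-2,4-dioxocyclohexane-1-carboxylate} (diastereomer mixture), via the open-chain bis-Michael adduct 10 (not isolated)
Conditions: NaH (2.4 equiv), THF, 0 °C to rt; then 5 (slow addition), allyl alcohol (0.2 equiv), reflux; 1 M HCl
Reagents that add atoms: none
Why: Proposed new method: the preformed disodio derivative of 9 adds through each malonate carbon to the β-carbon of 5 (C2-C1 and C2'-C1' bonds, adduct 10), proton transfer through allyl alcohol moves each ketone enolate to the methyl side, and this enolate is acylated by a geminal allyl ester (C4-C3 and C4'-C3' bonds) with loss of allyloxide, which at once deprotonates the new 1,3-dione. The closest known reaction type is the base-mediated Michael-Claisen [3+3] condensation of unsubstituted malonates with alk-3-en-2-ones to 6-alkyl-2,4-dioxocyclohexane-1-carboxylates; new here are the 2-substituted malonate carbon, which becomes quaternary, and the twofold run on one molecule. Each of the two rings closes in the same mode, a favoured 6-(enolendo)-exo-trig Claisen acylation. The four new stereocentres (C1 and C2 of each ring) are under no control, and a mixture of diastereomers is accepted because all four carbons become sp2 in step 7. The step needs the reversible, sterically uphill Michael addition to be drained forwards, which the irreversible formation of the β-diketonate secures, and it needs 9 to be kept from E1cB loss of a malonate anion, which complete double deprotonation before the enone is added secures. Site selectivity in the acylation is secured by ring size, since the two geminal esters are constitutionally equivalent and an ester of the distal malonate could be reached only through an eight-membered ring.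

Step 6
Reactants: 11 diallyl 1,1'-methylenebis{6-[2-(4-benzyloxy-3-methoxyphenyl)ethyl]-2,4-dioxocyclohexane-1-carboxylate}
Product: 12 diallyl 1,1'-methylenebis{4-benzyloxy-6-[2-(4-benzyloxy-3-methoxyphenyl)ethyl]-2-oxocyclohex-3-ene-1-carboxylate}
Conditions: BnOH (6 equiv), TsOH·H2O (cat.), PhMe, Dean-Stark, reflux
Reagents that add atoms: benzyl alcohol, OCc1ccccc1
Why: In this acid-catalysed enol etherification of a cyclic 1,3-dione (vinylogous esterification), the alcohol adds to the C5 carbonyl flanked by two CH2 groups and not to C3 next to the quaternary C2, as is known for 4,4-disubstituted cyclohexane-1,3-diones, and the non-enolisable allyl β-keto ester survives.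

Step 7
Reactants: 12 diallyl 1,1'-methylenebis{4-benzyloxy-6-[2-(4-benzyloxy-3-methoxyphenyl)ethyl]-2-oxocyclohex-3-ene-1-carboxylate}
Product: 14 2,2'-methylenebis{5-benzyloxy-3-[2-(4-benzyloxy-3-methoxyphenyl)ethyl]phenol}, via the bis(cyclohexa-2,5-dienone) tautomer 13 (not isolated)
Conditions: Pd(OAc)2 (10 mol %), dppe (10 mol %), MeCN, reflux
Reagents that add atoms: none
Why: In the Tsuji palladium-catalysed decarboxylation-dehydrogenation of α,α-disubstituted allyl β-keto carboxylates, oxidative addition at the allyl ester and loss of CO2 give a π-allylpalladium enolate at C2-C3, β-hydride elimination of C1-H gives dienone 13 and propene, and 13 tautomerises to the phenol, with acetonitrile and a 1:1 Pd/dppe ratio favouring elimination over allylation.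

Step 8
Reactants: 14 2,2'-methylenebis{5-benzyloxy-3-[2-(4-benzyloxy-3-methoxyphenyl)ethyl]phenol}
Product: 15 bis{4-benzyloxy-2-[2-(4-benzyloxy-3-methoxyphenyl)ethyl]-6-methoxyphenyl}methane
Conditions: MeI (excess), K2CO3, DMF, 40 °C
Reagents that add atoms: iodomethane, CI
Why: Williamson O-methylation needs no selectivity here because the C3/C3' phenols are the only free hydroxyls, and excess MeI in DMF overcomes their ortho hindrance and mutual hydrogen bonding.

Step 9
Reactants: 15 bis{4-benzyloxy-2-[2-(4-benzyloxy-3-methoxyphenyl)ethyl]-6-methoxyphenyl}methane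
Product: 16 4,4'-methylenebis{3-[2-(4-hydroxy-3-methoxyphenyl)ethyl]-5-methoxyphenol} (target)
Conditions: H2 (1 atm), 10% Pd/C, EtOAc-MeOH, rt
Reagents that add atoms: none
Why: Catalytic hydrogenolysis cleaves all four aryl benzyl ethers, while the methyl ethers and the diarylmethane and bibenzyl C-C bonds are inert under these conditions.

**Compound list**
1 | 3-(4-hydroxy-3-methoxyphenyl)propan-1-ol (dihydroconiferyl alcohol) | COc1cc(CCCO)ccc1O | starting material
2 | 3-(4-benzyloxy-3-methoxyphenyl)propan-1-ol | COc1cc(CCCO)ccc1OCc1ccccc1 | intermediate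
3 | 3-(4-benzyloxy-3-methoxyphenyl)propanal | COc1cc(CCC=O)ccc1OCc1ccccc1 | intermediate
4 | 1-(triphenylphosphoranylidene)propan-2-one | CC(=O)C=P(c1ccccc1)(c1ccccc1)c1ccccc1 | starting material
5 | (E)-6-(4-benzyloxy-3-methoxyphenyl)hex-3-en-2-one | CC(=O)/C=C/CCc1ccc(OCc2ccccc2)c(OC)c1 | intermediate
6 | diallyl malonate | C=CCOC(=O)CC(=O)OCC=C | starting material
7 | formaldehyde | C=O | starting material
8 | diallyl 2-methylidenemalonate (not isolated) | C=C(C(=O)OCC=C)C(=O)OCC=C | intermediate
9 | tetraallyl propane-1,1,3,3-tetracarboxylate | C=CCOC(=O)C(CC(C(=O)OCC=C)C(=O)OCC=C)C(=O)OCC=C | intermediate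
10 | tetraallyl 4,8-bis[2-(4-benzyloxy-3-methoxyphenyl)ethyl]-2,10-dioxoundecane-5,5,7,7-tetracarboxylate (bis-Michael adduct, not isolated) | CC(=O)CC(CCc1ccc(OCc2ccccc2)c(OC)c1)C(C(=O)OCC=C)(C(=O)OCC=C)CC(C(=O)OCC=C)(C(=O)OCC=C)C(CCc1ccc(OCc2ccccc2)c(OC)c1)CC(C)=O | intermediate
11 | diallyl 1,1'-methylenebis{6-[2-(4-benzyloxy-3-methoxyphenyl)ethyl]-2,4-dioxocyclohexane-1-carboxylate} (diastereomer mixture) | C=CCOC(=O)C1(CC2(C(=O)OCC=C)C(CCc3ccc(OCc4ccccc4)c(OC)c3)CC(=O)CC2=O)C(CCc2ccc(OCc3ccccc3)c(OC)c2)CC(=O)CC1=O | intermediate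
12 | diallyl 1,1'-methylenebis{4-benzyloxy-6-[2-(4-benzyloxy-3-methoxyphenyl)ethyl]-2-oxocyclohex-3-ene-1-carboxylate} (diastereomer mixture) | C=CCOC(=O)C1(CC2(C(=O)OCC=C)C(CCc3ccc(OCc4ccccc4)c(OC)c3)CC(OCc3ccccc3)=CC2=O)C(CCc2ccc(OCc3ccccc3)c(OC)c2)CC(OCc2ccccc2)=CC1=O | intermediate
13 | 2,2'-methylenebis{5-benzyloxy-3-[2-(4-benzyloxy-3-methoxyphenyl)ethyl]cyclohexa-2,5-dien-1-one} (not isolated) | O=C1C=C(OCc2ccccc2)CC(CCc2ccc(OCc3ccccc3)c(OC)c2)=C1CC1=C(CCc2ccc(OCc3ccccc3)c(OC)c2)CC(OCc2ccccc2)=CC1=O | intermediate
14 | 2,2'-methylenebis{5-benzyloxy-3-[2-(4-benzyloxy-3-methoxyphenyl)ethyl]phenol} | Oc1cc(OCc2ccccc2)cc(CCc2ccc(OCc3ccccc3)c(OC)c2)c1Cc1c(O)cc(OCc2ccccc2)cc1CCc1ccc(OCc2ccccc2)c(OC)c1 | intermediate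
15 | bis{4-benzyloxy-2-[2-(4-benzyloxy-3-methoxyphenyl)ethyl]-6-methoxyphenyl}methane | COc1cc(OCc2ccccc2)cc(CCc2ccc(OCc3ccccc3)c(OC)c2)c1Cc1c(OC)cc(OCc2ccccc2)cc1CCc1ccc(OCc2ccccc2)c(OC)c1 | intermediate
16 | 4,4'-methylenebis{3-[2-(4-hydroxy-3-methoxyphenyl)ethyl]-5-methoxyphenol} (CNP0079383.0, achiral) | COc1cc(CCc2cc(O)cc(OC)c2Cc2c(CCc3ccc(O)c(OC)c3)cc(O)cc2OC)ccc1O | target

Total step count: 9.
Longest linear sequence: 8 steps (1, 2, 3, 5, 11, 12, 14, 15, 16).

**Steps most likely to fail**

Step 5. The conjugate addition has to build a quaternary carbon next to a tertiary one, and its equilibrium may lie too far back. Base-induced self-condensation of the enone, or fragmentation of the tetraester by retro-Michael loss of malonate, could then overtake the annulation. The second annulation may also stall after the first.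

The fallback uses known reactions only, sets out from 5 and comes back at 14. The rings are made singly with the parent malonate, and the CH2 bridge is put in afterwards at the vinylogous-ester stage. Enone 5 and dimethyl malonate (NaOMe, MeOH, reflux; the parent Michael-Claisen condensation) give methyl 6-[2-(4-benzyloxy-3-methoxyphenyl)ethyl]-2,4-dioxocyclohexane-1-carboxylate F1. Saponification followed by acidification and warming gives 5-[2-(4-benzyloxy-3-methoxyphenyl)ethyl]cyclohexane-1,3-dione F2. Because this dione is symmetric, BnOH/TsOH gives a single enol ether, 3-benzyloxy-5-[2-(4-benzyloxy-3-methoxyphenyl)ethyl]cyclohex-2-en-1-one F3. Kinetic α'-deprotonation (LDA, THF, -78 °C, Stork-Danheiser regiochemistry) and Eschenmoser's salt give the Mannich base 3-benzyloxy-6-(dimethylaminomethyl)-5-[2-(4-benzyloxy-3-methoxyphenyl)ethyl]cyclohex-2-en-1-one F4. MeI gives the corresponding trimethylammonium iodide F5, and aqueous NaHCO3 eliminates it to 3-benzyloxy-6-methylidene-5-[2-(4-benzyloxy-3-methoxyphenyl)ethyl]cyclohex-2-en-1-one F6. Michael addition of the kinetic lithium enolate of a second equivalent of F3 to F6 joins the halves as 6,6'-methylenebis{3-benzyloxy-5-[2-(4-benzyloxy-3-methoxyphenyl)ethyl]cyclohex-2-en-1-one} F7. This is dehydrogenated to 14 in the way set out under step 7.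

Step 7. β-Hydride elimination from the palladium enolate may be outrun by reductive elimination to the C2-allyl ketone. It may also be outrun by protonation of the enolate by the phenol that builds up, with transfer of the allyl group to oxygen.

The fallback sets out from 12 and comes back at 14, and it separates loss of the ester from dehydrogenation. Pd(PPh3)4 with HCO2H/Et3N in THF at rt (Tsuji decarboxylation-hydrogenolysis of allyl β-keto esters) gives 6,6'-methylenebis{3-benzyloxy-5-[2-(4-benzyloxy-3-methoxyphenyl)ethyl]cyclohex-2-en-1-one} F7. Double kinetic α'-deprotonation and silylation (LDA, TMSCl, THF, -78 °C) give the bis(trimethylsilyl dienol ether) F8. DDQ in CH2Cl2 (or Pd(OAc)2, Saegusa-Ito oxidation) followed by a mild acidic work-up gives 14.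

Step 6. The etherification may be slow at a dione that sits beside a quaternary carbon. Long heating with acid may then erode the C5/C3 selectivity or exchange the allyl ester for a benzyl ester.

The fallback sets out from 11, comes back at 12 and makes no new compound. The polarity is inverted: the dione serves as the acidic O-nucleophile in a Mitsunobu reaction (BnOH, PPh3, DIAD, THF, 0 °C to rt). The less hindered C5 oxygen attacks the benzyloxyphosphonium ion under neutral conditions at low temperature, so the esters are not touched.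

**Further compounds**
F1 | step 5 | methyl 6-[2-(4-benzyloxy-3-methoxyphenyl)ethyl]-2,4-dioxocyclohexane-1-carboxylate | COC(=O)C1C(CCc2ccc(OCc3ccccc3)c(OC)c2)CC(=O)CC1=O
F2 | step 5 | 5-[2-(4-benzyloxy-3-methoxyphenyl)ethyl]cyclohexane-1,3-dione | O=C1CC(=O)CC(CCc2ccc(OCc3ccccc3)c(OC)c2)C1
F3 | step 5 | 3-benzyloxy-5-[2-(4-benzyloxy-3-methoxyphenyl)ethyl]cyclohex-2-en-1-one | O=C1C=C(OCc2ccccc2)CC(CCc2ccc(OCc3ccccc3)c(OC)c2)C1
F4 | step 5 | 3-benzyloxy-6-(dimethylaminomethyl)-5-[2-(4-benzyloxy-3-methoxyphenyl)ethyl]cyclohex-2-en-1-one | CN(C)CC1C(CCc2ccc(OCc3ccccc3)c(OC)c2)CC(OCc2ccccc2)=CC1=O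
F5 | step 5 | ({4-benzyloxy-6-[2-(4-benzyloxy-3-methoxyphenyl)ethyl]-2-oxocyclohex-3-en-1-yl}methyl)trimethylammonium iodide | C[N+](C)(C)CC1C(CCc2ccc(OCc3ccccc3)c(OC)c2)CC(OCc2ccccc2)=CC1=O.[I-]
F6 | step 5 | 3-benzyloxy-6-methylidene-5-[2-(4-benzyloxy-3-methoxyphenyl)ethyl]cyclohex-2-en-1-one | C=C1C(CCc2ccc(OCc3ccccc3)c(OC)c2)CC(OCc2ccccc2)=CC1=O
F7 | step 5 | 6,6'-methylenebis{3-benzyloxy-5-[2-(4-benzyloxy-3-methoxyphenyl)ethyl]cyclohex-2-en-1-one} | O=C1C=C(OCc2ccccc2)CC(CCc2ccc(OCc3ccccc3)c(OC)c2)C1CC1C(CCc2ccc(OCc3ccccc3)c(OC)c2)CC(OCc2ccccc2)=CC1=O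
F8 | step 7 | bis{4-benzyloxy-6-[2-(4-benzyloxy-3-methoxyphenyl)ethyl]-2-(trimethylsilyloxy)cyclohexa-1,3-dien-1-yl}methane | C[Si](C)(C)OC1=C(CC2=C(O[Si](C)(C)C)C=C(OCc3ccccc3)CC2CCc2ccc(OCc3ccccc3)c(OC)c2)C(CCc2ccc(OCc3ccccc3)c(OC)c2)CC(OCc2ccccc2)=C1
F0 | step 6 | none | none
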